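The readings are calculated with constants of no real substance; noise was put on by code.

At early times, don't watch Q climb: watch the gap, the plateau minus Q, which is the fraction still missing. The dawn run is this same flask, and you take its 63.8% at 15.0 h as the plateau, a reading with its scatter.

the same everywhere: J 0.050 M

| run | remark | time |
|---|---|---|
| dawn | the very flask that is asked about, followed so far |  |
| flask |  | 3.0 d |

dawn run (percent of the J charged)

| time / h | Q / % |
|---|---|
| 3.00 | 48.2 |
| 5.00 | 57.9 |
| 10.0 | 63.3 |
| 15.0 | 63.8 |
| 30.0 | 62.3 |

(scatter of a reading: 0.5 percentage points)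

- what is said of Q includes X
- X is a solid; its amount is given per volume of the solution
- the earlier runs were read with a standard deviation of 0.5 percentage points
- reactions considered so far: J <-> Q; J <-> G; Q <-> G; J <-> D; X <-> Q

- time up to 3.0 d at which Q stands highest
- the amount of Q, in percent of the J charged, at that time
- the first time at which Q reaches 32%, in the same percent, in d

The gap is 16 percentage points at 3.00 h and 5.9 points at 5.00 h, so it closes at 0.486 h⁻¹. That gives 0.0594 d for the gap half-time, the half-life of a first-order approach to the plateau.

Now draw the curve. On this reckoning it leaves zero with a slope of 0.310 h⁻¹ of the charge. It crosses 32%, half the plateau, after one half-time, so at 0.0594 d. The knee follows: carried on from 5.00 h, the gap should be 0.52 points at 10.0 h, and the reading gives 0.5 points. Beyond that, the readings sink by 1.5 points in 15.0 h, a loss of 0.00100 h⁻¹ of the charge, poorly fixed against the scatter of 0.5 points. My estimate puts the peak where the gap closes just that fast, at 0.492 d, and I take its height as the plateau reading.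

The forecast, saying “The flask has the same charge as the dawn run”, gives 0.55 d, 63.9% and 0.066 d, times later than mine.

The flask gives 0.523 d, 63.7% and 0.0608 d.

    J ⇌ Q (K = 1.30, k = 0.00550 min⁻¹)
    J ⇌ G (K = 200, k = 0.00210 min⁻¹)
    Q ⇌ G (k = 0.00130 min⁻¹)
    J ⇌ D (K = 2.20, k = 4.00 × 10⁻⁴ min⁻¹)
    X ⇌ Q, rate k5*(cs5 - [Q]) while solid is left; crystals form when [Q] > cs5 (solubility = 0.530 mM, k = 0.0560 min⁻¹)

A neighbour charged with 0.013 M reaches a best of 58.3%, lower than this flask's. In this flask, 0.300 d is 5.05 half-times, which puts Q at 61.9%, and the flask then holds 62.0%.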